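All runs were computed for an exercise, and the scatter is random.

Read shares, not molarities.

| flask | starting material | free catalyst | time |
|---|---|---|---|
| dusk | 0.500 M | 0.00100 M |  |
| noon | 0.250 M | 0.00100 M |  |
| dawn | 0.500 M | 0.00300 M |  |
| summer | 1.00 M | 0.00100 M |  |
| spring | 2.30 M | 0.00100 M | 83 min |

| dusk run: time / min | dusk run: [product] / M | noon run: time / min | noon run: [product] / M | dawn run: time / min | dawn run: [product] / M | summer run: time / min | summer run: [product] / M |
|---|---|---|---|---|---|---|---|
| 6.3 | 0.065 | 6.3 | 0.039 | 6.3 | 0.210 | 6.3 | 0.128 |
| 19 | 0.135 | 19 | 0.070 | 19 | 0.370 | 19 | 0.283 |
| 37 | 0.197 | 37 | 0.093 | 37 | 0.426 | 37 | 0.373 |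
| 58 | 0.203 | 58 | 0.104 | 58 | 0.454 | 58 | 0.424 |
| 83 | 0.230 | 83 | 0.115 | 83 | 0.453 | 83 | 0.449 |

(readings scatter by 0.005 M)

1. the power of [starting material] that the first rate follows, about the charge of the dusk run; measure it at two percent of starting material made into product (one fixed amount of product, the same in the runs compared)
2. the power of [free catalyst] that the first rate follows, about the charge of the dusk run; measure it at two percent of starting material made into product
3. product in the spring run at 83 min, as a share of the starting material charged

- Overall: starting material -> product, with free catalyst as catalyst.
- Constant volume, constant temperature.
- An order is taken over about fifteen percent of the charge, up and down.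

Does the charge change the share turned? At 83 min, product stands at 46.0 % of the charge in the noon run, 46.0 % in the dusk run and 44.9 % in the summer run, across a factor of 4.00 in charge. So I put the power of starting material at 1: at a given free catalyst the flask is pseudo-first-order. The summer run then stands at 0.596 of the quantity I carry: the exposure, the natural log of the charge over the starting material left, which counts the lifetimes of starting material served so far.

Does exposure keep growing? In the summer run it gains 0.0217 min⁻¹ at first but 0.00177 min⁻¹ between the last two readings. This is no equilibrium, since the dawn run has turned 90.6 %. I read the fall as decay of free catalyst, with a lifetime of about 26.9 min, so 83 min is about 3.09 lifetimes.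

How does exposure follow catalyst? The dawn run reaches 2.36 against 0.616 for the dusk run, a ratio of 3.83 for 3.00 times the catalyst. That is an average power of 1.22, and I commit to that figure.

For the spring run I carry the summer exposure over, which gives 44.9 % turned.

The forecast gives powers of 1 and 1.3, the second above mine, and 45 % for the spring run, with “no visible saturation or product effect”.

The spring run gives 44.6 %, an exposure of 0.591. About the charge of the dusk run, the first rate follows starting material to the power 1.1 and free catalyst to the power 1.6. Across the wider step from the dusk run to the dawn run, 3.00 times the catalyst, the rate goes from 0.012 M min⁻¹ to 0.049 M min⁻¹, an average power of 1.30.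

    free catalyst + starting material → product + free catalyst (38.28 M⁻¹ min⁻¹)
    free catalyst → spent catalyst (0.04122 min⁻¹)
    free catalyst + impurity → spent catalyst

Exposure here is the catalytic constant times the free catalyst surviving the impurity, over the decay constant, scaled by the share of decay done by that time. The impurity leaves the dawn run 0.00266 M of free catalyst, so at 83 min the dawn run stands at an exposure of 2.39.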